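**Retrosynthetic overview**

The target is (−)-epicatechin 3-O-gallate-(4β→6)-(−)-epicatechin 3-O-gallate-(4β→8)-(−)-epicatechin 3-O-gallate. No ring is formed in the route: rings A, B and C of all three units and all C2/C3 stereocentres are bought with (−)-epicatechin 1, and every unit comes from one intermediate, tetrabenzyl ether 3.
Last disconnection: C4 (ring C, top unit)–C6 (ring A, middle unit), giving the dibrominated 4β-alkoxy monomer 11 and the dimeric nucleophile 14. The earlier disconnection, C4 (ring C, middle unit)–C8 (ring A, bottom unit), uses the same reaction (step 7).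
Enabling feature: C4 of the top unit is benzylic to ring A (para to C7–O, ortho to C5–O and C8a–O1) and trans-vicinal to the C3 galloyl ester, so it ionises to a dioxolanium-bridged cation open only on the β face. C6 of the middle unit is a phloroglucinol-type carbon between C5–O and C7–O.
Site control: bromine on C8 (middle), C6 (bottom) and C6/C8 (top) leaves C6 of the middle unit as the only unsubstituted ring-A carbon in both partners. The four bromines leave with the 21 benzyl groups in the final hydrogenolysis.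
Order: monomers (steps 1–6), dimer (step 7), bromine cap (step 8), trimer (step 9), global deprotection (step 10).

Key step: step 9

Remark: flavan numbering is used for every unit (O1, C2, C3, C4, C4a, C5–C8, C8a; ring A = benzo ring, ring C = pyran ring, ring B = C2 aryl). All units have the 2,3-cis (2R,3R) epicatechin configuration and both interflavan bonds are trans to the neighbouring C3 ester (4β). Compounds 1, 2, 4, 6 and 9 are taken as commercial.

**Route**

Step 1
Reactants: 1 (−)-epicatechin; 2 benzyl bromide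
Product: 3 5,7,3',4'-tetra-O-benzyl-(−)-epicatechin
Conditions: BnBr (4.4 equiv), K2CO3 (5 equiv), DMF, 0 °C to rt, argon
Reagents that add atoms: benzyl bromide (2), BrCc1ccccc1
Why: Williamson etherification in which carbonate deprotonates only the four phenols, so the C3 alcohol should stay free and no stereocentre is touched.

Step 2
Reactants: 3 5,7,3',4'-tetra-O-benzyl-(−)-epicatechin; 4 3,4,5-tris(benzyloxy)benzoic acid
Product: 5 5,7,3',4'-tetra-O-benzyl-(−)-epicatechin 3-O-(3,4,5-tri-O-benzylgallate)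
Conditions: 4 (1.5 equiv), N,N'-dicyclohexylcarbodiimide (DCC), 4-(dimethylamino)pyridine (cat.), CH2Cl2, rt
Reagents that add atoms: 3,4,5-tris(benzyloxy)benzoic acid (4), OC(=O)c6cc(OCc5ccccc5)c(OCc5ccccc5)c(OCc5ccccc5)c6
Why: Steglich esterification of the only free hydroxyl; the C3–O bond is not broken, so C3 keeps its configuration.

Step 3
Reactants: 3 5,7,3',4'-tetra-O-benzyl-(−)-epicatechin; 6 2-ethoxyethanol
Product: 7 5,7,3',4'-tetra-O-benzyl-4β-(2-ethoxyethoxy)epicatechin (ether trans to the C3 hydroxyl)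
Conditions: 2,3-dichloro-5,6-dicyano-1,4-benzoquinone (DDQ, 2 equiv), 2-ethoxyethanol (5 equiv), CH2Cl2, rt
Reagents that add atoms: 2-ethoxyethanol (6), CCOCCO
Why: DDQ benzylic oxidation (hydride abstraction from C4, which is para/ortho to the ring-A oxygens) followed by capture of the alcohol on the β face, anti to the cis C2 aryl and C3 hydroxyl groups, which should give the 3,4-trans ether.

Step 4
Reactants: 7 5,7,3',4'-tetra-O-benzyl-4β-(2-ethoxyethoxy)epicatechin; 4 3,4,5-tris(benzyloxy)benzoic acid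
Product: 8 5,7,3',4'-tetra-O-benzyl-4β-(2-ethoxyethoxy)epicatechin 3-O-(3,4,5-tri-O-benzylgallate)
Conditions: 4 (1.5 equiv), DCC, 4-(dimethylamino)pyridine, CH2Cl2, rt
Reagents that add atoms: 3,4,5-tris(benzyloxy)benzoic acid (4), OC(=O)c6cc(OCc5ccccc5)c(OCc5ccccc5)c(OCc5ccccc5)c6
Why: Steglich esterification under neutral conditions, which should leave the acid-labile C4 ether and all stereocentres untouched.

Step 5
Reactants: 8 5,7,3',4'-tetra-O-benzyl-4β-(2-ethoxyethoxy)epicatechin 3-O-(3,4,5-tri-O-benzylgallate); 9 N-bromosuccinimide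
Product: 10 8-bromo derivative of 8 (middle-unit electrophile)
Conditions: N-bromosuccinimide (1.05 equiv), CH2Cl2, −78 to −20 °C, dark
Reagents that add atoms: N-bromosuccinimide (9), O=C1CCC(=O)N1Br
Why: Electrophilic aromatic bromination; C8 is the most nucleophilic carbon of a benzylated flavan ring A, and one equivalent at low temperature should stop at the monobromide.

Step 6
Reactants: 8 5,7,3',4'-tetra-O-benzyl-4β-(2-ethoxyethoxy)epicatechin 3-O-(3,4,5-tri-O-benzylgallate); 9 N-bromosuccinimide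
Product: 11 6,8-dibromo derivative of 8 (top-unit electrophile)
Conditions: N-bromosuccinimide (2.3 equiv), CH2Cl2, 0 °C to rt, dark
Reagents that add atoms: N-bromosuccinimide (9), O=C1CCC(=O)N1Br
Why: Exhaustive electrophilic aromatic bromination of ring A (C8, then C6); ring B and the galloyl ring are far less electron-rich and should not react.

Step 7
Reactants: 10 8-bromo middle-unit electrophile; 5 5,7,3',4'-tetra-O-benzyl-(−)-epicatechin 3-O-(3,4,5-tri-O-benzylgallate)
Product: 13 [8-bromo-hepta-O-benzyl-epicatechin gallate]-(4β→8)-[hepta-O-benzyl-epicatechin gallate], via dioxolanium triflate 12 (not isolated)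
Conditions: 5 (2 equiv), Me3SiOSO2CF3 (0.2 equiv), 4 Å MS, CH2Cl2, −78 to −30 °C; then Et3N
Reagents that add atoms: none
Why: Lewis-acid-promoted Friedel–Crafts interflavan coupling in which the 4β ether ionises with anti participation of the C3 galloyl carbonyl to give dioxolanium ion 12, which the most nucleophilic carbon of 5 (C8 of ring A) should open from the β face, setting C4 of the middle unit trans to the ester, while the C8 bromine of 10 stops its self-condensation.

Step 8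
Reactants: 13 monobromo dimer; 9 N-bromosuccinimide
Product: 14 [8-bromo-hepta-O-benzyl-epicatechin gallate]-(4β→8)-[6-bromo-hepta-O-benzyl-epicatechin gallate]
Conditions: N-bromosuccinimide (1.0 equiv), CH2Cl2, −78 to −30 °C, dark
Reagents that add atoms: N-bromosuccinimide (9), O=C1CCC(=O)N1Br
Why: Electrophilic aromatic bromination; the bromine-free ring A of the bottom unit is far more electron-rich than the already brominated ring A of the middle unit, so one equivalent should go to C6 of the bottom unit only.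

Step 9
Reactants: 14 dibromo dimer; 11 6,8-dibromo top-unit electrophile
Product: 16 [6,8-dibromo-hepta-O-benzyl-epicatechin gallate]-(4β→6)-[8-bromo-hepta-O-benzyl-epicatechin gallate]-(4β→8)-[6-bromo-hepta-O-benzyl-epicatechin gallate], via dioxolanium triflate 15 (not isolated)
Conditions: 11 (1.5 equiv), Me3SiOSO2CF3 (0.3 equiv), 4 Å MS, CH2Cl2, −40 to 0 °C; then Et3N
Reagents that add atoms: none
Why: Me3SiOSO2CF3 silylates the 4β ether oxygen of 11, and the alkoxy group leaves with anti participation of the trans C3 galloyl carbonyl to give the α-face cis-fused dioxolanium ion 15 (in equilibrium with the ring-A-stabilised C4 benzylic cation), which C6 of the middle unit of 14 attacks at C4 before rearomatising. The closest known reaction type is the Lewis-acid-promoted Friedel–Crafts interflavan coupling of 4-alkoxyflavan electrophiles with benzyl-protected flavan nucleophiles, including union at C6 of 8-bromo nucleophiles. No ring of the target is closed; the only ring formed is the temporary dioxolanium ring (5-exo-tet neighbouring-group closure), which is opened again in the same operation. The one new stereocentre, C4 of the top unit, is set by substrate control: the α face carries the dioxolanium bridge and the cis C2 aryl group, so the arene can enter only from the β face, trans to the C3 ester (two inversions, overall retention). The step needs complete site selectivity among the aromatic positions of two large partners; this is secured because C8 of the middle unit and C6 of the bottom unit of 14 and C6/C8 of 11 carry bromine, so C6 of the middle unit is the only unsubstituted phloroglucinol-type carbon, the catechol and galloyl rings are too electron-poor to compete, neither partner can self-condense and product 16 has no nucleophilic site left. Low temperature and a modest excess of 11 should protect the existing C4–C8 bond from acid-induced cleavage.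

Step 10
Reactants: 16 tetrabromo henicosa-O-benzyl trimer
Product: 17 (−)-epicatechin 3-O-gallate-(4β→6)-(−)-epicatechin 3-O-gallate-(4β→8)-(−)-epicatechin 3-O-gallate (CNP0183218.1)
Conditions: H2 (1 atm), Pd(OH)2 on carbon, Et3N (4.5 equiv), THF/MeOH/H2O, rt; filtration under argon
Reagents that add atoms: none
Why: Heterogeneous hydrogenolysis of the 21 benzyl ethers combined with hydrodehalogenation of the four aryl bromides, with Et3N trapping HBr so that the acid-labile interflavan bonds survive; the alkyl gallate esters, the C2–O1 bonds and all stereocentres should not be affected.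

**Compound list**

1 | (−)-epicatechin | O[C@@H]1Cc2c(O)cc(O)cc2O[C@@H]1c1ccc(O)c(O)c1 | starting material
2 | benzyl bromide | BrCc1ccccc1 | starting material
3 | 5,7,3',4'-tetra-O-benzyl-(−)-epicatechin | O[C@@H]1Cc2c(OCc5ccccc5)cc(OCc5ccccc5)cc2O[C@@H]1c7ccc(OCc5ccccc5)c(OCc5ccccc5)c7 | intermediate
4 | 3,4,5-tris(benzyloxy)benzoic acid | OC(=O)c6cc(OCc5ccccc5)c(OCc5ccccc5)c(OCc5ccccc5)c6 | starting material
5 | 5,7,3',4'-tetra-O-benzyl-(−)-epicatechin 3-O-(3,4,5-tri-O-benzylgallate) (hepta-O-benzyl-epicatechin gallate, bottom-unit nucleophile) | O=C(O[C@@H]1Cc2c(OCc5ccccc5)cc(OCc5ccccc5)cc2O[C@@H]1c7ccc(OCc5ccccc5)c(OCc5ccccc5)c7)c6cc(OCc5ccccc5)c(OCc5ccccc5)c(OCc5ccccc5)c6 | intermediate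
6 | 2-ethoxyethanol | CCOCCO | starting material
7 | 5,7,3',4'-tetra-O-benzyl-4β-(2-ethoxyethoxy)epicatechin (2,3-cis, 3,4-trans) | O[C@@H]1[C@@H](OCCOCC)c2c(OCc5ccccc5)cc(OCc5ccccc5)cc2O[C@@H]1c7ccc(OCc5ccccc5)c(OCc5ccccc5)c7 | intermediate
8 | 5,7,3',4'-tetra-O-benzyl-4β-(2-ethoxyethoxy)epicatechin 3-O-(3,4,5-tri-O-benzylgallate) | O=C(O[C@@H]1[C@@H](OCCOCC)c2c(OCc5ccccc5)cc(OCc5ccccc5)cc2O[C@@H]1c7ccc(OCc5ccccc5)c(OCc5ccccc5)c7)c6cc(OCc5ccccc5)c(OCc5ccccc5)c(OCc5ccccc5)c6 | intermediate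
9 | N-bromosuccinimide | O=C1CCC(=O)N1Br | starting material
10 | 8-bromo derivative of 8 (middle-unit electrophile) | O=C(O[C@@H]1[C@@H](OCCOCC)c2c(OCc5ccccc5)cc(OCc5ccccc5)c(Br)c2O[C@@H]1c7ccc(OCc5ccccc5)c(OCc5ccccc5)c7)c6cc(OCc5ccccc5)c(OCc5ccccc5)c(OCc5ccccc5)c6 | intermediate
11 | 6,8-dibromo derivative of 8 (top-unit electrophile) | O=C(O[C@@H]1[C@@H](OCCOCC)c2c(OCc5ccccc5)c(Br)c(OCc5ccccc5)c(Br)c2O[C@@H]1c7ccc(OCc5ccccc5)c(OCc5ccccc5)c7)c6cc(OCc5ccccc5)c(OCc5ccccc5)c(OCc5ccccc5)c6 | intermediate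
12 | C3/C4 cis-fused 2-(3,4,5-tribenzyloxyphenyl)-1,3-dioxolan-2-ylium triflate from 10 (not isolated) | O1[C@@H]2[C@H]([O+]=C1c6cc(OCc5ccccc5)c(OCc5ccccc5)c(OCc5ccccc5)c6)c3c(OCc5ccccc5)cc(OCc5ccccc5)c(Br)c3O[C@@H]2c7ccc(OCc5ccccc5)c(OCc5ccccc5)c7.[O-]S(=O)(=O)C(F)(F)F | intermediate
13 | [8-bromo-hepta-O-benzyl-epicatechin gallate]-(4β→8)-[hepta-O-benzyl-epicatechin gallate] | c1c(OCc5ccccc5)c(Br)c2c(c1OCc5ccccc5)[C@H](c8c(OCc5ccccc5)cc(OCc5ccccc5)c9c8O[C@H](c7ccc(OCc5ccccc5)c(OCc5ccccc5)c7)[C@H](OC(=O)c6cc(OCc5ccccc5)c(OCc5ccccc5)c(OCc5ccccc5)c6)C9)[C@@H](OC(=O)c6cc(OCc5ccccc5)c(OCc5ccccc5)c(OCc5ccccc5)c6)[C@@H](c7ccc(OCc5ccccc5)c(OCc5ccccc5)c7)O2 | intermediate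
14 | [8-bromo-hepta-O-benzyl-epicatechin gallate]-(4β→8)-[6-bromo-hepta-O-benzyl-epicatechin gallate] | c1c(OCc5ccccc5)c(Br)c2c(c1OCc5ccccc5)[C@H](c8c(OCc5ccccc5)c(Br)c(OCc5ccccc5)c9c8O[C@H](c7ccc(OCc5ccccc5)c(OCc5ccccc5)c7)[C@H](OC(=O)c6cc(OCc5ccccc5)c(OCc5ccccc5)c(OCc5ccccc5)c6)C9)[C@@H](OC(=O)c6cc(OCc5ccccc5)c(OCc5ccccc5)c(OCc5ccccc5)c6)[C@@H](c7ccc(OCc5ccccc5)c(OCc5ccccc5)c7)O2 | intermediate
15 | C3/C4 cis-fused 2-(3,4,5-tribenzyloxyphenyl)-1,3-dioxolan-2-ylium triflate from 11 (not isolated) | O1[C@@H]2[C@H]([O+]=C1c6cc(OCc5ccccc5)c(OCc5ccccc5)c(OCc5ccccc5)c6)c3c(OCc5ccccc5)c(Br)c(OCc5ccccc5)c(Br)c3O[C@@H]2c7ccc(OCc5ccccc5)c(OCc5ccccc5)c7.[O-]S(=O)(=O)C(F)(F)F | intermediate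
16 | [6,8-dibromo-hepta-O-benzyl-epicatechin gallate]-(4β→6)-[8-bromo-hepta-O-benzyl-epicatechin gallate]-(4β→8)-[6-bromo-hepta-O-benzyl-epicatechin gallate] | O=C(O[C@@H]1[C@@H](c3c(OCc5ccccc5)c(Br)c4c(c3OCc5ccccc5)[C@H](c8c(OCc5ccccc5)c(Br)c(OCc5ccccc5)c9c8O[C@H](c7ccc(OCc5ccccc5)c(OCc5ccccc5)c7)[C@H](OC(=O)c6cc(OCc5ccccc5)c(OCc5ccccc5)c(OCc5ccccc5)c6)C9)[C@@H](OC(=O)c6cc(OCc5ccccc5)c(OCc5ccccc5)c(OCc5ccccc5)c6)[C@@H](c7ccc(OCc5ccccc5)c(OCc5ccccc5)c7)O4)c2c(OCc5ccccc5)c(Br)c(OCc5ccccc5)c(Br)c2O[C@@H]1c7ccc(OCc5ccccc5)c(OCc5ccccc5)c7)c6cc(OCc5ccccc5)c(OCc5ccccc5)c(OCc5ccccc5)c6 | intermediate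
17 | (−)-epicatechin 3-O-gallate-(4β→6)-(−)-epicatechin 3-O-gallate-(4β→8)-(−)-epicatechin 3-O-gallate | O=C(O[C@@H]1[C@@H](c2c(O)cc3c(c2O)[C@H](c2c(O)cc(O)c4c2O[C@H](c2ccc(O)c(O)c2)[C@H](OC(=O)c2cc(O)c(O)c(O)c2)C4)[C@@H](OC(=O)c2cc(O)c(O)c(O)c2)[C@@H](c2ccc(O)c(O)c2)O3)c2c(O)cc(O)cc2O[C@@H]1c1ccc(O)c(O)c1)c1cc(O)c(O)c(O)c1 | target

**Step count and risks**

Total step count: 10. Longest linear sequence: 8 steps (1, 3, 4, 5, 7, 8, 9, 10).

Steps most likely to fail:

Step 9. The doubly brominated, ester-bearing electrophile may ionise slowly, and the crowded, bromine-deactivated C6 of a dimer may capture the cation slowly. Elimination or hydrolysis of the cation, or acid-induced cleavage of the existing C4–C8 bond, could then win. The fallback builds the same C4–C6 bond at monomer level with orthogonal leaving groups; it sets out from 10 and comes back to the route at 17. Compound 10 is treated with thiophenol and BF3·OEt2 (CH2Cl2, −40 °C) to exchange the C4 ether for sulfur, giving the 8-bromo-4β-phenylthio monomer F1, whose C–S bond is inert to an oxophilic silyl triflate. Me3SiOSO2CF3-promoted coupling of 11 with the small monomer F1, whose only free ring-A carbon is C6, should give the 4β→6-linked phenylthio dimer F2. Thiophilic activation of F2 with AgBF4 in the presence of excess 5, which reacts through its most nucleophilic C8 and therefore needs no bromine cap, should give the tribromo trimer F3. The conditions of step 10 then convert F3 into 17.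

Step 7. The cation may be attacked in part through C6 instead of C8 of 5, and the ester-retarded ionisation may be incomplete. The fallback moves esterification after the C–C bond formation; it sets out from 7 and comes back at 13. N-bromosuccinimide (1.05 equiv, CH2Cl2, −78 °C) converts 7 into the 8-bromo alcohol F4. Me3SiOSO2CF3-promoted coupling of F4 with excess 3, the free-hydroxyl version of this coupling with the closest precedent, should give the 8-bromo diol dimer F5. Two-fold Steglich esterification of F5 with 4 (DCC, 4-(dimethylamino)pyridine) returns 13.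

Step 10. Hydrodebromination at four hindered C–Br bonds may be incomplete, bromide may poison the catalyst, and HBr may cleave interflavan bonds during the long exhaustive debenzylation. The fallback separates the two tasks; it sets out from 16 and comes back at 17. Radical hydrodebromination with Bu3SnH and azobisisobutyronitrile (toluene, 90 °C) should give the bromine-free henicosa-O-benzyl trimer F6. Neutral hydrogenolysis of F6 (H2, Pd(OH)2 on carbon, THF/MeOH, rt) then gives 17 without any acid being formed.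

**Further compounds**

F1 | step 9 | 8-bromo-5,7,3',4'-tetra-O-benzyl-4β-(phenylthio)epicatechin 3-O-(3,4,5-tri-O-benzylgallate) | O=C(O[C@@H]1[C@@H](Sc8ccccc8)c2c(OCc5ccccc5)cc(OCc5ccccc5)c(Br)c2O[C@@H]1c7ccc(OCc5ccccc5)c(OCc5ccccc5)c7)c6cc(OCc5ccccc5)c(OCc5ccccc5)c(OCc5ccccc5)c6
F2 | step 9 | [6,8-dibromo-hepta-O-benzyl-epicatechin gallate]-(4β→6)-[8-bromo-4β-(phenylthio)-hepta-O-benzyl-epicatechin gallate] | O=C(O[C@@H]1[C@@H](c3c(OCc5ccccc5)c(Br)c4c(c3OCc5ccccc5)[C@H](Sc8ccccc8)[C@@H](OC(=O)c6cc(OCc5ccccc5)c(OCc5ccccc5)c(OCc5ccccc5)c6)[C@@H](c7ccc(OCc5ccccc5)c(OCc5ccccc5)c7)O4)c2c(OCc5ccccc5)c(Br)c(OCc5ccccc5)c(Br)c2O[C@@H]1c7ccc(OCc5ccccc5)c(OCc5ccccc5)c7)c6cc(OCc5ccccc5)c(OCc5ccccc5)c(OCc5ccccc5)c6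
F3 | step 9 | [6,8-dibromo-hepta-O-benzyl-epicatechin gallate]-(4β→6)-[8-bromo-hepta-O-benzyl-epicatechin gallate]-(4β→8)-[hepta-O-benzyl-epicatechin gallate] | O=C(O[C@@H]1[C@@H](c3c(OCc5ccccc5)c(Br)c4c(c3OCc5ccccc5)[C@H](c8c(OCc5ccccc5)cc(OCc5ccccc5)c9c8O[C@H](c7ccc(OCc5ccccc5)c(OCc5ccccc5)c7)[C@H](OC(=O)c6cc(OCc5ccccc5)c(OCc5ccccc5)c(OCc5ccccc5)c6)C9)[C@@H](OC(=O)c6cc(OCc5ccccc5)c(OCc5ccccc5)c(OCc5ccccc5)c6)[C@@H](c7ccc(OCc5ccccc5)c(OCc5ccccc5)c7)O4)c2c(OCc5ccccc5)c(Br)c(OCc5ccccc5)c(Br)c2O[C@@H]1c7ccc(OCc5ccccc5)c(OCc5ccccc5)c7)c6cc(OCc5ccccc5)c(OCc5ccccc5)c(OCc5ccccc5)c6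
F4 | step 7 | 8-bromo-5,7,3',4'-tetra-O-benzyl-4β-(2-ethoxyethoxy)epicatechin | O[C@@H]1[C@@H](OCCOCC)c2c(OCc5ccccc5)cc(OCc5ccccc5)c(Br)c2O[C@@H]1c7ccc(OCc5ccccc5)c(OCc5ccccc5)c7
F5 | step 7 | [8-bromo-5,7,3',4'-tetra-O-benzylepicatechin]-(4β→8)-[5,7,3',4'-tetra-O-benzylepicatechin] (3,3''-diol) | c1c(OCc5ccccc5)c(Br)c2c(c1OCc5ccccc5)[C@H](c8c(OCc5ccccc5)cc(OCc5ccccc5)c9c8O[C@H](c7ccc(OCc5ccccc5)c(OCc5ccccc5)c7)[C@H](O)C9)[C@@H](O)[C@@H](c7ccc(OCc5ccccc5)c(OCc5ccccc5)c7)O2
F6 | step 10 | [hepta-O-benzyl-epicatechin gallate]-(4β→6)-[hepta-O-benzyl-epicatechin gallate]-(4β→8)-[hepta-O-benzyl-epicatechin gallate] | O=C(O[C@@H]1[C@@H](c3c(OCc5ccccc5)cc4c(c3OCc5ccccc5)[C@H](c8c(OCc5ccccc5)cc(OCc5ccccc5)c9c8O[C@H](c7ccc(OCc5ccccc5)c(OCc5ccccc5)c7)[C@H](OC(=O)c6cc(OCc5ccccc5)c(OCc5ccccc5)c(OCc5ccccc5)c6)C9)[C@@H](OC(=O)c6cc(OCc5ccccc5)c(OCc5ccccc5)c(OCc5ccccc5)c6)[C@@H](c7ccc(OCc5ccccc5)c(OCc5ccccc5)c7)O4)c2c(OCc5ccccc5)cc(OCc5ccccc5)cc2O[C@@H]1c7ccc(OCc5ccccc5)c(OCc5ccccc5)c7)c6cc(OCc5ccccc5)c(OCc5ccccc5)c(OCc5ccccc5)c6
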